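Everything rests on disconnecting the Cα–Cβ bond of the guaiacylglycerol chain: Cα is the benzylic carbinol carbon on the 4-hydroxy-3-methoxyphenyl ring, Cβ the carbon carrying the aryl ether oxygen and Cγ (CH2OH). The key step exploits this anti (erythro) β-hydroxy-α-aryloxy pattern: with Cγ at the carboxyl level, Cβ is the α-carbon of an aryloxyacetyl imide and Cα an aldehyde carbon. A magnesium-catalysed, auxiliary-controlled anti-aldol unites imide 16, which already carries the complete furofuran (the 3,7-dioxabicyclo[3.3.0]octane rings), with vanillin acetate 17, forming Cα–Cβ and setting both stereocentres (αR,βS) in one operation.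

Key step: step 9

Remark: locants are Cα/Cβ/Cγ for the glycerol chain and C7–C9 (guaiacyl half) and C7'–C9' (syringyl half) for the furofuran; 8 and 9 are carried as epimer mixtures at the guaiacyl carbinol carbon (left undefined in their SMILES) because step 5 ionizes that centre; the facial sense assumed for the anti-aldol (steps 9 and the step-2 fallback) is that of a magnesium-chelated enolate.

Step 1
Reactants: 1 syringaldehyde
Product: 2 3,5-dimethoxy-4-(triisopropylsilyloxy)benzaldehyde
Conditions: TIPSCl, imidazole, DMF, rt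
Reagents that add atoms: TIPSCl, CC(C)[Si](Cl)(C(C)C)C(C)C
Why: Imidazole-mediated O-silylation of the hindered phenol; the TIPS aryl ether should survive the amide base, hydride, acid, zerovalent palladium and carbonate used later and is removed last by fluoride.

Step 2
Reactants: 2 3,5-dimethoxy-4-(triisopropylsilyloxy)benzaldehyde; 3 methyl 4-oxobutanoate
Product: 6 (4S)-4-[(S)-hydroxy{3,5-dimethoxy-4-(triisopropylsilyloxy)phenyl}methyl]dihydrofuran-2(3H)-one, via aldol aldehyde 4 (not isolated), via diol ester 5 (not isolated)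
Conditions: D-proline (30 mol%), DMF, 4 °C; then NaBH4, MeOH, −20 → 0 °C; aq. NH4Cl
Reagents that add atoms: none
Why: Proline-catalysed enamine cross-aldol of the aldehyde donor with the non-enolizable aryl aldehyde gives the anti-aldol, D-proline setting C8' (S) and C7' (S) through the carboxylic-acid-directed transition state; NaBH4 then reduces the aldehyde and the primary alcohol lactonizes onto the methyl ester (known organocatalytic route to β-(hydroxyalkyl)-γ-butyrolactones).

Step 3
Reactants: 6 the lactone; 7 4-(allyloxy)-3-methoxybenzaldehyde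
Product: 8 (3R,4S)-3-{[4-(allyloxy)-3-methoxyphenyl](hydroxy)methyl}-4-[(S)-hydroxy{3,5-dimethoxy-4-(triisopropylsilyloxy)phenyl}methyl]dihydrofuran-2(3H)-one (epimer mixture at the new carbinol carbon)
Conditions: LiN(SiMe3)2 (2.3 equiv), THF, −78 °C; then 7; AcOH quench at −78 °C
Reagents that add atoms: none
Why: Aldol addition of the lithium alkoxide–enolate dianion of a β-substituted γ-butyrolactone; the aldehyde approaches the enolate face anti to the C4 substituent, which sets C8 (3,4-trans), while the new carbinol centre C7 forms as an epimer mixture that step 5 erases.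

Step 4
Reactants: 8 the aldol lactone
Product: 9 (2S,3S)-2-{[4-(allyloxy)-3-methoxyphenyl](hydroxy)methyl}-3-[(S)-hydroxy{3,5-dimethoxy-4-(triisopropylsilyloxy)phenyl}methyl]butane-1,4-diol (epimer mixture at the guaiacyl carbinol carbon)
Conditions: LiAlH4, THF, 0 °C → rt
Reagents that add atoms: none
Why: Hydride reduction of the lactone to the 1,4-diol; no stereocentre is touched, and the aryl silyl and allyl ethers are inert at this temperature.

Step 5
Reactants: 9 the tetraol
Product: 11 (1R,3aS,4R,6aS)-1-[4-(allyloxy)-3-methoxyphenyl]-4-[3,5-dimethoxy-4-(triisopropylsilyloxy)phenyl]tetrahydro-1H,3H-furo[3,4-c]furan, via monocyclic tetrahydrofuran diol 10 (not isolated)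
Conditions: TFA (5 equiv), CH2Cl2, −20 → 0 °C; Et3N quench as soon as 10 is consumed
Reagents that add atoms: none
Why: SN1 cyclodehydration: acid ionizes both electron-rich benzylic carbinols, each cation is captured by the 1,4-related primary hydroxyl, and the allylic-strain-minimized cation conformer places each aryl group trans to the neighbouring ring carbon, so C7 and C7' should emerge exo (R,R) whatever the carbinol configuration, with the (8S,8'S) centres enforcing the cis ring fusion.

Step 6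
Reactants: 11 the allyl ether
Product: 12 4-{(1R,3aS,4R,6aS)-4-[3,5-dimethoxy-4-(triisopropylsilyloxy)phenyl]tetrahydro-1H,3H-furo[3,4-c]furan-1-yl}-2-methoxyphenol
Conditions: Pd(PPh3)4 (5 mol%), morpholine, THF, rt
Reagents that add atoms: none
Why: Tsuji–Trost deallylation: zerovalent palladium ionizes the aryl allyl ether to a π-allyl complex that morpholine traps, under neutral conditions that leave the aryl silyl ether and the benzylic ethers untouched.

Step 7
Reactants: 13 (S)-4-benzyl-oxazolidin-2-one; 14 bromoacetyl bromide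
Product: 15 (S)-4-benzyl-3-(2-bromoacetyl)oxazolidin-2-one
Conditions: n-BuLi, THF, −78 °C; then 14, −78 → 0 °C
Reagents that add atoms: none
Why: N-acylation of the lithiated oxazolidinone, the acyl bromide reacting far faster than the alkyl bromide.

Step 8
Reactants: 12 the phenol; 15 the bromoacetyl imide
Product: 16 (S)-4-benzyl-3-{2-[4-{(1R,3aS,4R,6aS)-4-[3,5-dimethoxy-4-(triisopropylsilyloxy)phenyl]tetrahydro-1H,3H-furo[3,4-c]furan-1-yl}-2-methoxyphenoxy]acetyl}oxazolidin-2-one
Conditions: K2CO3, MeCN, rt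
Reagents that add atoms: none
Why: Williamson etherification: the guaiacyl phenoxide displaces the activated α-bromide of the imide by SN2, and the hindered silyl ether on the other phenol is stable to carbonate in an aprotic solvent.

Step 9
Reactants: 16 the aryloxyacetyl imide; 17 4-formyl-2-methoxyphenyl acetate (vanillin acetate)
Product: 19 (S)-4-benzyl-3-[(2R,3R)-3-(4-acetoxy-3-methoxyphenyl)-3-hydroxy-2-(aryloxy)propanoyl]oxazolidin-2-one (aryloxy = the furofuran-bearing 2-methoxyphenoxy group of 16), via trimethylsilyl ether 18 (not isolated)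
Conditions: MgCl2 (20 mol%), NaSbF6 (40 mol%), Et3N, TMSCl, EtOAc, rt; then citric acid, MeOH, 0 °C
Reagents that add atoms: none
Why: Soft enolization of the magnesium-chelated imide (MgCl2, Et3N) gives the Z-enolate, which adds to the aldehyde through a boat-like transition state on six-coordinate magnesium, and TMSCl silylates the aldolate so that the metal turns over. The closest known reaction type is the magnesium-halide-catalysed direct anti-aldol of chiral N-acyloxazolidinones with aromatic aldehydes, here run on an aryloxyacetyl imide. No ring is closed; the new bond is Cα–Cβ between the two fragments. Cβ (R) is controlled by the auxiliary, since the aldehyde reaches the chelated enolate on the face opposite the benzyl group (the facial sense of enolate alkylations with this auxiliary); Cα (R) follows from the boat arrangement, which gives the anti (erythro) adduct. The step needs anti over syn selectivity and reaction at the imide CH2 only: the magnesium manifold instead of a boron enolate (which gives the syn, threo isomer) secures the first, and the single acidic site plus the acetate-activated, non-enolizable aldehyde secure the second. The amine-buffered medium spares the acid-labile benzylic ethers of the furofuran and the aryl silyl ether.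

Step 10
Reactants: 19 the anti-aldol adduct
Product: 20 (1R,2S)-1-(4-hydroxy-3-methoxyphenyl)-2-[4-{(1R,3aS,4R,6aS)-4-[3,5-dimethoxy-4-(triisopropylsilyloxy)phenyl]tetrahydro-1H,3H-furo[3,4-c]furan-1-yl}-2-methoxyphenoxy]propane-1,3-diol
Conditions: LiBH4 (excess), THF–MeOH, 0 °C → rt
Reagents that add atoms: none
Why: Reductive cleavage of the N-acyl oxazolidinone to the primary alcohol (Cγ) releases the auxiliary without touching Cα or Cβ, and the same hydride removes the aryl acetate, so the guaiacyl phenol is freed in the same operation.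

Step 11
Reactants: 20 the silyl ether
Product: 21 target
Conditions: Bu4NF, AcOH, THF, 0 °C
Reagents that add atoms: none
Why: Fluoride cleavage of the aryl triisopropylsilyl ether, buffered with acetic acid so that the p-hydroxybenzyl alcohol and the benzylic ethers are not exposed to free phenoxide or strong acid.

Compound list
1 | syringaldehyde (4-hydroxy-3,5-dimethoxybenzaldehyde) | COc1cc(C=O)cc(OC)c1O | starting material
2 | 3,5-dimethoxy-4-(triisopropylsilyloxy)benzaldehyde | COc1cc(C=O)cc(OC)c1O[Si](C(C)C)(C(C)C)C(C)C | intermediate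
3 | methyl 4-oxobutanoate | COC(=O)CCC=O | starting material
4 | methyl (3R,4S)-3-formyl-4-hydroxy-4-[3,5-dimethoxy-4-(triisopropylsilyloxy)phenyl]butanoate (aldol aldehyde, formed in the flask) | COC(=O)C[C@@H](C=O)[C@H](O)c1cc(OC)c(O[Si](C(C)C)(C(C)C)C(C)C)c(OC)c1 | intermediate
5 | methyl (3S,4S)-4-hydroxy-3-(hydroxymethyl)-4-[3,5-dimethoxy-4-(triisopropylsilyloxy)phenyl]butanoate (diol ester, formed in the flask) | COC(=O)C[C@@H](CO)[C@H](O)c1cc(OC)c(O[Si](C(C)C)(C(C)C)C(C)C)c(OC)c1 | intermediate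
6 | (4S)-4-[(S)-hydroxy{3,5-dimethoxy-4-(triisopropylsilyloxy)phenyl}methyl]dihydrofuran-2(3H)-one | O=C1C[C@@H](CO1)[C@H](O)c1cc(OC)c(O[Si](C(C)C)(C(C)C)C(C)C)c(OC)c1 | intermediate
7 | 4-(allyloxy)-3-methoxybenzaldehyde | C=CCOc1ccc(C=O)cc1OC | starting material
8 | (3R,4S)-3-{[4-(allyloxy)-3-methoxyphenyl](hydroxy)methyl}-4-[(S)-hydroxy{3,5-dimethoxy-4-(triisopropylsilyloxy)phenyl}methyl]dihydrofuran-2(3H)-one, epimer mixture at the guaiacyl carbinol carbon | O=C1[C@@H](C(O)c2ccc(OCC=C)c(OC)c2)[C@@H](CO1)[C@H](O)c1cc(OC)c(O[Si](C(C)C)(C(C)C)C(C)C)c(OC)c1 | intermediate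
9 | (2S,3S)-2-{[4-(allyloxy)-3-methoxyphenyl](hydroxy)methyl}-3-[(S)-hydroxy{3,5-dimethoxy-4-(triisopropylsilyloxy)phenyl}methyl]butane-1,4-diol, epimer mixture at the guaiacyl carbinol carbon | OC[C@@H](C(O)c1ccc(OCC=C)c(OC)c1)[C@@H](CO)[C@H](O)c1cc(OC)c(O[Si](C(C)C)(C(C)C)C(C)C)c(OC)c1 | intermediate
10 | {(2R,3S,4S)-2-[4-(allyloxy)-3-methoxyphenyl]-4-[(S)-hydroxy{3,5-dimethoxy-4-(triisopropylsilyloxy)phenyl}methyl]tetrahydrofuran-3-yl}methanol (formed in the flask) | C=CCOc1ccc([C@@H]2OC[C@@H]([C@H](O)c3cc(OC)c(O[Si](C(C)C)(C(C)C)C(C)C)c(OC)c3)[C@H]2CO)cc1OC | intermediate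
11 | (1R,3aS,4R,6aS)-1-[4-(allyloxy)-3-methoxyphenyl]-4-[3,5-dimethoxy-4-(triisopropylsilyloxy)phenyl]tetrahydro-1H,3H-furo[3,4-c]furan | C=CCOc1ccc([C@@H]2OC[C@@H]3[C@H]2CO[C@H]3c2cc(OC)c(O[Si](C(C)C)(C(C)C)C(C)C)c(OC)c2)cc1OC | intermediate
12 | 4-{(1R,3aS,4R,6aS)-4-[3,5-dimethoxy-4-(triisopropylsilyloxy)phenyl]tetrahydro-1H,3H-furo[3,4-c]furan-1-yl}-2-methoxyphenol | Oc1ccc([C@@H]2OC[C@@H]3[C@H]2CO[C@H]3c2cc(OC)c(O[Si](C(C)C)(C(C)C)C(C)C)c(OC)c2)cc1OC | intermediate
13 | (S)-4-benzyl-oxazolidin-2-one | O=C1N[C@@H](Cc2ccccc2)CO1 | starting material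
14 | bromoacetyl bromide | BrCC(Br)=O | starting material
15 | (S)-4-benzyl-3-(2-bromoacetyl)oxazolidin-2-one | O=C1N(C(=O)CBr)[C@@H](Cc2ccccc2)CO1 | intermediate
16 | (S)-4-benzyl-3-{2-[4-{(1R,3aS,4R,6aS)-4-[3,5-dimethoxy-4-(triisopropylsilyloxy)phenyl]tetrahydro-1H,3H-furo[3,4-c]furan-1-yl}-2-methoxyphenoxy]acetyl}oxazolidin-2-one | O=C1N(C(=O)COc2ccc([C@@H]3OC[C@@H]4[C@H]3CO[C@H]4c3cc(OC)c(O[Si](C(C)C)(C(C)C)C(C)C)c(OC)c3)cc2OC)[C@@H](Cc2ccccc2)CO1 | intermediate
17 | 4-formyl-2-methoxyphenyl acetate (vanillin acetate) | CC(=O)Oc1ccc(C=O)cc1OC | starting material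
18 | O-trimethylsilyl ether of 19 at the Cα hydroxyl (formed in the flask) | CC(=O)Oc1ccc([C@@H](O[Si](C)(C)C)[C@H](C(=O)N2C(=O)OC[C@@H]2Cc2ccccc2)Oc2ccc([C@@H]3OC[C@@H]4[C@H]3CO[C@H]4c3cc(OC)c(O[Si](C(C)C)(C(C)C)C(C)C)c(OC)c3)cc2OC)cc1OC | intermediate
19 | (S)-4-benzyl-3-[(2R,3R)-3-(4-acetoxy-3-methoxyphenyl)-3-hydroxy-2-(aryloxy)propanoyl]oxazolidin-2-one, aryloxy as in 16 | CC(=O)Oc1ccc([C@@H](O)[C@H](C(=O)N2C(=O)OC[C@@H]2Cc2ccccc2)Oc2ccc([C@@H]3OC[C@@H]4[C@H]3CO[C@H]4c3cc(OC)c(O[Si](C(C)C)(C(C)C)C(C)C)c(OC)c3)cc2OC)cc1OC | intermediate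
20 | (1R,2S)-1-(4-hydroxy-3-methoxyphenyl)-2-[4-{(1R,3aS,4R,6aS)-4-[3,5-dimethoxy-4-(triisopropylsilyloxy)phenyl]tetrahydro-1H,3H-furo[3,4-c]furan-1-yl}-2-methoxyphenoxy]propane-1,3-diol | COc1cc([C@@H](O)[C@H](CO)Oc2ccc([C@@H]3OC[C@@H]4[C@H]3CO[C@H]4c3cc(OC)c(O[Si](C(C)C)(C(C)C)C(C)C)c(OC)c3)cc2OC)ccc1O | intermediate
21 | target, (αR,βS; 7R,8S,7'R,8'S) | COc1cc([C@@H](O)[C@H](CO)Oc2ccc([C@@H]3OC[C@@H]4[C@H]3CO[C@H]4c3cc(OC)c(O)c(OC)c3)cc2OC)ccc1O | target

Total step count: 11. Longest linear sequence: 10 steps (steps 1–6, then 8–11); step 7 is a one-step side branch.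

Steps most likely to fail

Step 9 (key step). The anti selectivity may erode through a competing chair-like or aryloxy-chelated transition state, the facial sense may not follow the chelated-enolate model, or catalyst turnover may stall with the bulky imide. The fallback uses the boron-mediated syn-aldol known for aryloxyacetyl oxazolidinones, followed by inversion of the carbinol centre. It sets out from 12, which is alkylated (K2CO3, MeCN) with (R)-4-benzyl-3-(2-bromoacetyl)oxazolidin-2-one F1, made from commercial (R)-4-benzyl-oxazolidin-2-one and 14 with n-BuLi. This gives the (R)-auxiliary aryloxyacetyl imide F2. An Evans syn-aldol of F2 with 17 (Bu2BOTf, i-Pr2NEt, CH2Cl2, −78 → 0 °C) should give the syn (threo) adduct F3, in which Cβ already has the required configuration. Mitsunobu inversion of Cα (4-nitrobenzoic acid, PPh3, DIAD, THF, 0 °C) then gives the anti 4-nitrobenzoate F4. LiBH4 cleaves the auxiliary, the nitrobenzoate and the acetate together, and the sequence comes back to the route at 20.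

Step 5. The less donor-activated syringyl carbinol may ionize too slowly, a benzylic cation may be captured by the other benzylic hydroxyl or by the second arene ring, and prolonged acid may re-ionize the guaiacyl benzylic ether of the product and erode the exo configuration at C7. The fallback closes the two rings in separate events and forms the labile guaiacyl benzylic ether last, by oxidation instead of acid. It sets out from 6 and 7. Aldehyde 7 is reduced (NaBH4, MeOH) to [4-(allyloxy)-3-methoxyphenyl]methanol F5 and brominated (PBr3, Et2O, 0 °C) to 4-(allyloxy)-3-methoxybenzyl bromide F6. The dianion of 6 (LiN(SiMe3)2, THF, −78 °C) is alkylated with F6, anti to the C4 substituent, to give the trans benzyl lactone F7. LiAlH4 gives the triol F8. Mild acid (camphorsulfonic acid, CH2Cl2, 0 °C) then ionizes the only benzylic carbinol present and closes the syringyl-side ring to the 2-aryl-tetrahydrofuran F9. Finally DDQ (CH2Cl2, pH 7 buffer, 0 °C) oxidizes the guaiacyl benzylic CH2 to the cation, which the remaining primary hydroxyl captures on the exo face, and the sequence comes back to the route at 11.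

Step 2. Enamine addition to the electron-rich, hindered aldehyde may be slow, so that self-aldolization of the donor and erosion of enantiopurity compete. The fallback replaces organocatalysis by an auxiliary-controlled anti-aldol that delivers the aldolate already silylated, which blocks lactonization through the benzylic oxygen. It sets out from 13 and 2. Auxiliary 13 is acylated (n-BuLi, THF, −78 °C, methyl 4-chloro-4-oxobutanoate) to (S)-4-benzyl-3-(4-methoxy-4-oxobutanoyl)oxazolidin-2-one F10. The magnesium-catalysed anti-aldol of F10 with 2 (MgCl2, NaSbF6, Et3N, TMSCl, EtOAc, rt) should give the anti O-trimethylsilyl adduct F11. LiBH4 (THF, 0 °C) reduces the imide, the primary alkoxide lactonizes onto the methyl ester, and a citric acid work-up removes the silyl group, so the sequence comes back to the route at 6.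

Further compounds
F1 | step 9 | (R)-4-benzyl-3-(2-bromoacetyl)oxazolidin-2-one | O=C1N(C(=O)CBr)[C@H](Cc2ccccc2)CO1
F2 | step 9 | (R)-4-benzyl-3-{2-[4-{(1R,3aS,4R,6aS)-4-[3,5-dimethoxy-4-(triisopropylsilyloxy)phenyl]tetrahydro-1H,3H-furo[3,4-c]furan-1-yl}-2-methoxyphenoxy]acetyl}oxazolidin-2-one | O=C1N(C(=O)COc2ccc([C@@H]3OC[C@@H]4[C@H]3CO[C@H]4c3cc(OC)c(O[Si](C(C)C)(C(C)C)C(C)C)c(OC)c3)cc2OC)[C@H](Cc2ccccc2)CO1
F3 | step 9 | (R)-4-benzyl-3-[(2R,3S)-3-(4-acetoxy-3-methoxyphenyl)-3-hydroxy-2-(aryloxy)propanoyl]oxazolidin-2-one (syn adduct, aryloxy as in 16) | CC(=O)Oc1ccc([C@H](O)[C@H](C(=O)N2C(=O)OC[C@H]2Cc2ccccc2)Oc2ccc([C@@H]3OC[C@@H]4[C@H]3CO[C@H]4c3cc(OC)c(O[Si](C(C)C)(C(C)C)C(C)C)c(OC)c3)cc2OC)cc1OC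
F4 | step 9 | (R)-4-benzyl-3-[(2R,3R)-3-(4-acetoxy-3-methoxyphenyl)-3-(4-nitrobenzoyloxy)-2-(aryloxy)propanoyl]oxazolidin-2-one | CC(=O)Oc1ccc([C@@H](OC(=O)c2ccc(cc2)[N+](=O)[O-])[C@H](C(=O)N2C(=O)OC[C@H]2Cc2ccccc2)Oc2ccc([C@@H]3OC[C@@H]4[C@H]3CO[C@H]4c3cc(OC)c(O[Si](C(C)C)(C(C)C)C(C)C)c(OC)c3)cc2OC)cc1OC
F5 | step 5 | [4-(allyloxy)-3-methoxyphenyl]methanol | C=CCOc1ccc(CO)cc1OC
F6 | step 5 | 4-(allyloxy)-3-methoxybenzyl bromide | C=CCOc1ccc(CBr)cc1OC
F7 | step 5 | (3S,4S)-3-[4-(allyloxy)-3-methoxybenzyl]-4-[(S)-hydroxy{3,5-dimethoxy-4-(triisopropylsilyloxy)phenyl}methyl]dihydrofuran-2(3H)-one | O=C1[C@@H](Cc2ccc(OCC=C)c(OC)c2)[C@@H](CO1)[C@H](O)c1cc(OC)c(O[Si](C(C)C)(C(C)C)C(C)C)c(OC)c1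
F8 | step 5 | (2S,3S)-2-[4-(allyloxy)-3-methoxybenzyl]-3-[(S)-hydroxy{3,5-dimethoxy-4-(triisopropylsilyloxy)phenyl}methyl]butane-1,4-diol | OC[C@@H](Cc1ccc(OCC=C)c(OC)c1)[C@@H](CO)[C@H](O)c1cc(OC)c(O[Si](C(C)C)(C(C)C)C(C)C)c(OC)c1
F9 | step 5 | {(2R,3S,4S)-4-[4-(allyloxy)-3-methoxybenzyl]-2-[3,5-dimethoxy-4-(triisopropylsilyloxy)phenyl]tetrahydrofuran-3-yl}methanol | C=CCOc1ccc(C[C@@H]2CO[C@@H](c3cc(OC)c(O[Si](C(C)C)(C(C)C)C(C)C)c(OC)c3)[C@@H]2CO)cc1OC
F10 | step 2 | (S)-4-benzyl-3-(4-methoxy-4-oxobutanoyl)oxazolidin-2-one | COC(=O)CCC(=O)N1C(=O)OC[C@@H]1Cc1ccccc1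
F11 | step 2 | methyl (3R)-4-[(4S)-4-benzyl-2-oxo-oxazolidin-3-yl]-3-[(S)-{3,5-dimethoxy-4-(triisopropylsilyloxy)phenyl}(trimethylsilyloxy)methyl]-4-oxobutanoate | COC(=O)C[C@@H](C(=O)N1C(=O)OC[C@@H]1Cc1ccccc1)[C@H](O[Si](C)(C)C)c1cc(OC)c(O[Si](C(C)C)(C(C)C)C(C)C)c(OC)c1
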